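**Assumption:** the target SMILES has no stereocentre and no E/Z element (the prenyl alkene carries two methyl groups). The target is therefore achiral and there is no enantiomer to select. The one stereocentre that appears on the way (in 10) is racemic and is erased in step 9.

## Retrosynthetic overview

1. The target comes from its 6-O-TIPS, 2'-O-allyl ether by a one-pot Pd(0) deallylation and fluoride desilylation.
2. The furan ring is the only ring made, since both benzene rings are bought. It is cut at C2=C3 by a new intramolecular ester Wittig reaction of an α-methoxy ylide, whose OMe becomes the 3-OMe.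
3. The ylide comes from an α-methoxyphosphonium salt, that from a dimethyl acetal, and that from an O-aroylated salicylaldehyde (C3 is the formyl carbon, C2 the ester carbonyl carbon).
4. The ester comes from a 5-prenyl-4-silyloxysalicylaldehyde and 2-(allyloxy)-4-methoxybenzoyl chloride.
5. The prenyl group comes from a Stille coupling on 5-bromo-2,4-dihydroxybenzaldehyde, and the acid chloride from methyl 4-methoxysalicylate.

## Route

**Step 1**
Reactants: 1 5-bromo-2,4-dihydroxybenzaldehyde
Product: 2 5-bromo-2-hydroxy-4-[(triisopropylsilyl)oxy]benzaldehyde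
Conditions: TIPSCl (1.05 equiv), imidazole (2.2 equiv), DMF, 0 °C to rt
Reagents that add atoms: triisopropylsilyl chloride, CC(C)[Si](Cl)(C(C)C)C(C)C
Why: The 2-OH is hydrogen-bonded to the formyl group, so the free and more acidic 4-OH is silylated selectively (chemoselective phenol silylation).

**Step 2**
Reactants: 2 5-bromo-2-hydroxy-4-[(triisopropylsilyl)oxy]benzaldehyde
Product: 3 2-hydroxy-5-(3-methylbut-2-en-1-yl)-4-[(triisopropylsilyl)oxy]benzaldehyde
Conditions: prenylSnBu3 (1.3 equiv), Pd(PPh3)4 (5 mol %), degassed DMF, 90 °C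
Reagents that add atoms: tributyl(3-methylbut-2-en-1-yl)stannane, CCCC[Sn](CCCC)(CCCC)CC=C(C)C
Why: Stille cross-coupling of a 5-bromosalicylaldehyde runs under neutral conditions that spare CHO, the free OH and OTIPS, and prenylstannanes deliver mainly the linear (α-coupled) prenyl arene.

**Step 3**
Reactants: 4 methyl 2-hydroxy-4-methoxybenzoate
Product: 5 methyl 2-(allyloxy)-4-methoxybenzoate
Conditions: allyl bromide (1.3 equiv), K2CO3 (2 equiv), DMF, 60 °C
Reagents that add atoms: allyl bromide, C=CCBr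
Why: Williamson ether synthesis on the only phenol gives a small ortho protecting group that tolerates acid, base and silyl triflate.

**Step 4**
Reactants: 5 methyl 2-(allyloxy)-4-methoxybenzoate
Product: 6 2-(allyloxy)-4-methoxybenzoic acid
Conditions: LiOH·H2O (3 equiv), THF–MeOH–H2O, 50 °C; then 1 M HCl
Reagents that add atoms: lithium hydroxide, [Li+].[OH-]
Why: Ester saponification, to which the allyl and methyl aryl ethers are inert.

**Step 5**
Reactants: 6 2-(allyloxy)-4-methoxybenzoic acid
Product: 7 2-(allyloxy)-4-methoxybenzoyl chloride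
Conditions: (COCl)2 (1.5 equiv), DMF (cat.), CH2Cl2, 0 °C to rt; evaporate, use crude
Reagents that add atoms: oxalyl chloride, O=C(Cl)C(=O)Cl
Why: Vilsmeier-catalysed acid chloride formation gives only gaseous side products and leaves the ethers untouched.

**Step 6**
Reactants: 3 2-hydroxy-5-(3-methylbut-2-en-1-yl)-4-[(triisopropylsilyl)oxy]benzaldehyde; 7 2-(allyloxy)-4-methoxybenzoyl chloride
Product: 8 2-formyl-4-(3-methylbut-2-en-1-yl)-5-[(triisopropylsilyl)oxy]phenyl 2-(allyloxy)-4-methoxybenzoate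
Conditions: Et3N (2 equiv), DMAP (10 mol %), CH2Cl2, 0 °C to rt
Reagents that add atoms: none
Why: DMAP-catalysed O-acylation of the only free phenol with an acid chloride overcomes the hydrogen bond to the aldehyde and joins the two halves.

**Step 7**
Reactants: 8 2-formyl-4-(3-methylbut-2-en-1-yl)-5-[(triisopropylsilyl)oxy]phenyl 2-(allyloxy)-4-methoxybenzoate
Product: 9 2-(dimethoxymethyl)-4-(3-methylbut-2-en-1-yl)-5-[(triisopropylsilyl)oxy]phenyl 2-(allyloxy)-4-methoxybenzoate
Conditions: HC(OMe)3 (5 equiv), PPTS (5 mol %), MeOH–CH2Cl2, rt; Et3N quench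
Reagents that add atoms: trimethyl orthoformate, COC(OC)OC
Why: Acid-catalysed acetalisation driven by the orthoformate, with an acid too weak to affect the prenyl alkene, the aryl TIPS ether or the deactivated aryl benzoate.

**Step 8**
Reactants: 9 2-(dimethoxymethyl)-4-(3-methylbut-2-en-1-yl)-5-[(triisopropylsilyl)oxy]phenyl 2-(allyloxy)-4-methoxybenzoate
Product: 10 {[2-{[2-(allyloxy)-4-methoxybenzoyl]oxy}-5-(3-methylbut-2-en-1-yl)-4-[(triisopropylsilyl)oxy]phenyl](methoxy)methyl}triphenylphosphonium trifluoromethanesulfonate (racemic)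
Conditions: PPh3 (1.2 equiv), TMSOTf (1.05 equiv), CH2Cl2, −40 to 0 °C; precipitate with dry Et2O–pentane under Ar, use at once
Reagents that add atoms: triphenylphosphine, c1ccc(cc1)P(c1ccccc1)c1ccccc1; trimethylsilyl trifluoromethanesulfonate, C[Si](C)(C)OS(=O)(=O)C(F)(F)F
Why: Silyl triflate ionises the acetal to an oxocarbenium ion stabilised by the para silyloxy group, and PPh3 captures it (known α-alkoxyphosphonium, or O,P-acetal, salt formation from acetals); excess PPh3 buffers traces of acid, and the new stereocentre is racemic and erased in step 9.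

**Step 9**
Reactants: 10 {[2-{[2-(allyloxy)-4-methoxybenzoyl]oxy}-5-(3-methylbut-2-en-1-yl)-4-[(triisopropylsilyl)oxy]phenyl](methoxy)methyl}triphenylphosphonium trifluoromethanesulfonate
Product: 12 2-[2-(allyloxy)-4-methoxyphenyl]-3-methoxy-5-(3-methylbut-2-en-1-yl)-6-[(triisopropylsilyl)oxy]-1-benzofuran, via 2-[methoxy(triphenyl-λ5-phosphanylidene)methyl]-4-(3-methylbut-2-en-1-yl)-5-[(triisopropylsilyl)oxy]phenyl 2-(allyloxy)-4-methoxybenzoate 11 (not isolated)
Conditions: KHMDS (1.1 equiv), THF, −78 °C to rt, then 50 °C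
Reagents that add atoms: none
Why: Proposed new method: an intramolecular ester Wittig olefination of an α-methoxybenzylidene ylide derived from an O,P-acetal, which closes the furan ring, forms C2=C3 and delivers the 3-OMe in one event; KHMDS removes the only acidic C–H (α to P+), the ylide carbon is made more nucleophilic by the α-oxygen and is held 1,5 to the aryl-ester carbonyl, so it adds 5-exo-trig to a fused oxaphosphetane whose cycloreversion expels Ph3P=O irreversibly (P=O bond plus benzofuran aromaticity), while the competing O-to-C acyl transfer to a β-ketophosphonium phenoxide is reversible and feeds back into the same oxaphosphetane; the closest known reaction types are the intramolecular Wittig benzofuran synthesis from o-acyloxybenzylphosphonium salts (H or carbon on the ylide carbon) and the intermolecular Wittig reaction of α-alkoxybenzyl ylides with aldehydes, but to my knowledge an α-alkoxy ylide has not been olefinated with an ester and 3-alkoxybenzofurans have not been made this way; no stereocentre is formed.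

**Step 10**
Reactants: 12 2-[2-(allyloxy)-4-methoxyphenyl]-3-methoxy-5-(3-methylbut-2-en-1-yl)-6-[(triisopropylsilyl)oxy]-1-benzofuran
Product: 14 2-(2-hydroxy-4-methoxyphenyl)-3-methoxy-5-(3-methylbut-2-en-1-yl)-1-benzofuran-6-ol, via 5-methoxy-2-{3-methoxy-5-(3-methylbut-2-en-1-yl)-6-[(triisopropylsilyl)oxy]-1-benzofuran-2-yl}phenol 13 (not isolated)
Conditions: Pd(PPh3)4 (5 mol %), morpholine (3 equiv), THF, rt; then AcOH (3 equiv), TBAF (1.2 equiv), 0 °C to rt, under Ar
Reagents that add atoms: none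
Why: Tsuji–Trost deallylation with morpholine as allyl acceptor, then buffered fluoride cleavage of the aryl silyl ether; both are non-acidic and non-reductive, so the prenyl group next to the new phenol, the 3-methoxy enol ether and the methyl ethers survive.

## Compound list

1 | 5-bromo-2,4-dihydroxybenzaldehyde | O=Cc1cc(Br)c(O)cc1O | starting material
2 | 5-bromo-2-hydroxy-4-[(triisopropylsilyl)oxy]benzaldehyde | O=Cc1cc(Br)c(O[Si](C(C)C)(C(C)C)C(C)C)cc1O | intermediate
3 | 2-hydroxy-5-(3-methylbut-2-en-1-yl)-4-[(triisopropylsilyl)oxy]benzaldehyde | O=Cc1cc(CC=C(C)C)c(O[Si](C(C)C)(C(C)C)C(C)C)cc1O | intermediate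
4 | methyl 2-hydroxy-4-methoxybenzoate | COC(=O)c1ccc(OC)cc1O | starting material
5 | methyl 2-(allyloxy)-4-methoxybenzoate | COC(=O)c1ccc(OC)cc1OCC=C | intermediate
6 | 2-(allyloxy)-4-methoxybenzoic acid | OC(=O)c1ccc(OC)cc1OCC=C | intermediate
7 | 2-(allyloxy)-4-methoxybenzoyl chloride | ClC(=O)c1ccc(OC)cc1OCC=C | intermediate
8 | 2-formyl-4-(3-methylbut-2-en-1-yl)-5-[(triisopropylsilyl)oxy]phenyl 2-(allyloxy)-4-methoxybenzoate | O=Cc1cc(CC=C(C)C)c(O[Si](C(C)C)(C(C)C)C(C)C)cc1OC(=O)c1ccc(OC)cc1OCC=C | intermediate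
9 | 2-(dimethoxymethyl)-4-(3-methylbut-2-en-1-yl)-5-[(triisopropylsilyl)oxy]phenyl 2-(allyloxy)-4-methoxybenzoate | COC(OC)c1cc(CC=C(C)C)c(O[Si](C(C)C)(C(C)C)C(C)C)cc1OC(=O)c1ccc(OC)cc1OCC=C | intermediate
10 | {[2-{[2-(allyloxy)-4-methoxybenzoyl]oxy}-5-(3-methylbut-2-en-1-yl)-4-[(triisopropylsilyl)oxy]phenyl](methoxy)methyl}triphenylphosphonium trifluoromethanesulfonate (racemic) | COC(c1cc(CC=C(C)C)c(O[Si](C(C)C)(C(C)C)C(C)C)cc1OC(=O)c1ccc(OC)cc1OCC=C)[P+](c1ccccc1)(c1ccccc1)c1ccccc1.[O-]S(=O)(=O)C(F)(F)F | intermediate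
11 | 2-[methoxy(triphenyl-λ5-phosphanylidene)methyl]-4-(3-methylbut-2-en-1-yl)-5-[(triisopropylsilyl)oxy]phenyl 2-(allyloxy)-4-methoxybenzoate (ylide) | COC(c1cc(CC=C(C)C)c(O[Si](C(C)C)(C(C)C)C(C)C)cc1OC(=O)c1ccc(OC)cc1OCC=C)=P(c1ccccc1)(c1ccccc1)c1ccccc1 | intermediate
12 | 2-[2-(allyloxy)-4-methoxyphenyl]-3-methoxy-5-(3-methylbut-2-en-1-yl)-6-[(triisopropylsilyl)oxy]-1-benzofuran | COc1ccc(-c2oc3cc(O[Si](C(C)C)(C(C)C)C(C)C)c(CC=C(C)C)cc3c2OC)c(OCC=C)c1 | intermediate
13 | 5-methoxy-2-{3-methoxy-5-(3-methylbut-2-en-1-yl)-6-[(triisopropylsilyl)oxy]-1-benzofuran-2-yl}phenol | COc1ccc(-c2oc3cc(O[Si](C(C)C)(C(C)C)C(C)C)c(CC=C(C)C)cc3c2OC)c(O)c1 | intermediate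
14 | 2-(2-hydroxy-4-methoxyphenyl)-3-methoxy-5-(3-methylbut-2-en-1-yl)-1-benzofuran-6-ol (achiral) | COc1ccc(-c2oc3cc(O)c(CC=C(C)C)cc3c2OC)c(O)c1 | target

## Step count

- Total step count: 10.
- Longest linear sequence: 8 steps (steps 3 to 10, from 4). The branch from 1 has 7 steps.

## The three steps most likely to fail

**Step 9 (the proposed new step).**
- Risk: the fully substituted ylide carbon may be too hindered to reach the electron-rich benzoate carbonyl.
- Risk: the adduct may stop at O-to-C acyl transfer.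
- Risk: the ylide may lose PPh3.

The fallback uses known chemistry only, sets out from 5 and 3, and comes back to the route at 12. Ester 5 is reduced with LiAlH4 (THF, 0 °C) to [2-(allyloxy)-4-methoxyphenyl]methanol F1. With tetrahydrothiophene and HBF4·OEt2 (CH2Cl2, rt) this gives 1-[2-(allyloxy)-4-methoxybenzyl]tetrahydrothiophenium tetrafluoroborate F2. KHMDS (2.1 equiv, THF, −78 °C to rt) on a mixture of F2 and aldehyde 3 generates the sulfur ylide [2-(allyloxy)-4-methoxyphenyl](tetrahydrothiophenium-1-yl)methanide F3. This ylide adds to the aldehyde in Corey–Chaykovsky fashion. The ortho phenoxide then displaces tetrahydrothiophene at the activated benzylic carbon, a formal [4+1] annulation of a salicylaldehyde. The product is racemic 2-[2-(allyloxy)-4-methoxyphenyl]-5-(3-methylbut-2-en-1-yl)-6-[(triisopropylsilyl)oxy]-2,3-dihydro-1-benzofuran-3-ol F4. Dess–Martin oxidation (CH2Cl2, NaHCO3) gives racemic 2-[2-(allyloxy)-4-methoxyphenyl]-5-(3-methylbut-2-en-1-yl)-6-[(triisopropylsilyl)oxy]-1-benzofuran-3(2H)-one F5. O-Methylation of its enolate with the hard electrophile Me2SO4 (K2CO3, degassed acetone) aromatises it to 12.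

**Step 8.**
- Risk: the neighbouring ester carbonyl may trap the oxocarbenium ion as a benzodioxinylium ion.
- Risk: PPh3 may be methylated by the oxocarbenium ion, returning aldehyde 8.
- Risk: the salt may hydrolyse on isolation.

The fallback reverses the order of P–C and O-acyl bond formation. It sets out from 3 and 7 and comes back at 11, and so at 12. Aldehyde 3 is treated with HC(OMe)3 and Ph3P·HBF4 (MeCN, rt to 40 °C). The acetal 2-(dimethoxymethyl)-4-(3-methylbut-2-en-1-yl)-5-[(triisopropylsilyl)oxy]phenol F6 forms in the flask. With no ester present, it passes on to {[2-hydroxy-5-(3-methylbut-2-en-1-yl)-4-[(triisopropylsilyl)oxy]phenyl](methoxy)methyl}triphenylphosphonium tetrafluoroborate F7. Acid chloride 7 and Et3N (2.5 equiv, toluene, rt to 80 °C) then acylate the phenol. This gives {[2-{[2-(allyloxy)-4-methoxybenzoyl]oxy}-5-(3-methylbut-2-en-1-yl)-4-[(triisopropylsilyl)oxy]phenyl](methoxy)methyl}triphenylphosphonium tetrafluoroborate F8. F8 is deprotonated in the same pot to ylide 11, as in the classical one-pot acylation and Wittig protocol.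

**Step 2.**
- Risk: oxidative addition into the hindered, electron-rich bromide may be slow.
- Risk: partial γ-coupling may give the reverse-prenyl isomer.

The fallback builds the prenyl group in two stages. It sets out from 2 and comes back at 3. Stille coupling of 2 with the unhindered and regiochemically unambiguous allyltributylstannane (Pd(PPh3)4, DMF, 80 °C) gives 5-allyl-2-hydroxy-4-[(triisopropylsilyl)oxy]benzaldehyde F9. Cross-metathesis of F9 with excess 2-methylbut-2-ene (Grubbs II, 3 mol %, CH2Cl2, 40 °C) gives 3.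

## Further compounds

F1 | step 9 | [2-(allyloxy)-4-methoxyphenyl]methanol | OCc1ccc(OC)cc1OCC=C
F2 | step 9 | 1-[2-(allyloxy)-4-methoxybenzyl]tetrahydrothiophenium tetrafluoroborate | C=CCOc1cc(OC)ccc1C[S+]1CCCC1.F[B-](F)(F)F
F3 | step 9 | [2-(allyloxy)-4-methoxyphenyl](tetrahydrothiophenium-1-yl)methanide (sulfur ylide, formed in the flask) | C=CCOc1cc(OC)ccc1[CH-][S+]1CCCC1
F4 | step 9 | 2-[2-(allyloxy)-4-methoxyphenyl]-5-(3-methylbut-2-en-1-yl)-6-[(triisopropylsilyl)oxy]-2,3-dihydro-1-benzofuran-3-ol (racemic, C2/C3 configuration not controlled, both centres erased later) | COc1ccc(C2Oc3cc(O[Si](C(C)C)(C(C)C)C(C)C)c(CC=C(C)C)cc3C2O)c(OCC=C)c1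
F5 | step 9 | 2-[2-(allyloxy)-4-methoxyphenyl]-5-(3-methylbut-2-en-1-yl)-6-[(triisopropylsilyl)oxy]-1-benzofuran-3(2H)-one (racemic, centre erased on O-methylation) | COc1ccc(C2Oc3cc(O[Si](C(C)C)(C(C)C)C(C)C)c(CC=C(C)C)cc3C2=O)c(OCC=C)c1
F6 | step 8 | 2-(dimethoxymethyl)-4-(3-methylbut-2-en-1-yl)-5-[(triisopropylsilyl)oxy]phenol | COC(OC)c1cc(CC=C(C)C)c(O[Si](C(C)C)(C(C)C)C(C)C)cc1O
F7 | step 8 | {[2-hydroxy-5-(3-methylbut-2-en-1-yl)-4-[(triisopropylsilyl)oxy]phenyl](methoxy)methyl}triphenylphosphonium tetrafluoroborate (racemic) | COC(c1cc(CC=C(C)C)c(O[Si](C(C)C)(C(C)C)C(C)C)cc1O)[P+](c1ccccc1)(c1ccccc1)c1ccccc1.F[B-](F)(F)F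
F8 | step 8 | {[2-{[2-(allyloxy)-4-methoxybenzoyl]oxy}-5-(3-methylbut-2-en-1-yl)-4-[(triisopropylsilyl)oxy]phenyl](methoxy)methyl}triphenylphosphonium tetrafluoroborate (racemic) | COC(c1cc(CC=C(C)C)c(O[Si](C(C)C)(C(C)C)C(C)C)cc1OC(=O)c1ccc(OC)cc1OCC=C)[P+](c1ccccc1)(c1ccccc1)c1ccccc1.F[B-](F)(F)F
F9 | step 2 | 5-allyl-2-hydroxy-4-[(triisopropylsilyl)oxy]benzaldehyde | O=Cc1cc(CC=C)c(O[Si](C(C)C)(C(C)C)C(C)C)cc1O
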